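The readings come from a simulation for an exercise; noise was put on by code.

The charge of substrate is conserved, so whatever is neither left nor target stands in a gap that the readings do not show, and I worked from that gap.

| flask | substrate | first nucleophile | second nucleophile | protic impurity | temperature | remark | time |
|---|---|---|---|---|---|---|---|
| south | 10 mM | 60 mM | 40 mM | 6 mM | 45 °C | run made earlier |  |
| north | 40 mM | 60 mM | 40 mM | 6 mM | 78 °C | run made earlier |  |
| north-east | 20 mM | 120 mM | 40 mM | 6 mM | 45 °C | run made earlier |  |
| eta | 20 mM | 60.0 mM | 40.0 mM | 6.00 mM |  | at 30 °C until 10 min, from then on at 90 °C | 20 min |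
| zeta | 20 mM | 60.0 mM | 40.0 mM | 6.00 mM | 90 °C |  | 20 min |
| gamma | 20 mM | 60.0 mM | 40.0 mM | 6.00 mM | 60 °C |  | 20 min |
| theta | 20 mM | 60.0 mM | 40.0 mM | 6.00 mM | 30 °C |  | 20 min |

| run | time / min | target / % | substrate / % |
|---|---|---|---|
| south | 20.0 | 0.1 | 100.1 |
| south | 60.0 | 0.6 | 99.3 |
| south | 120 | 1.5 | 97.5 |
| south | 150 | 1.5 | 96.6 |
| south | 240 | 2.5 | 95.3 |
| north | 10.0 | 3.6 | 91.9 |
| north | 20.0 | 6.9 | 84.8 |
| north | 25.0 | 8.9 | 81.7 |
| north | 40.0 | 14.8 | 74.3 |
| north | 50.0 | 17.5 | 68.8 |
| north-east | 50.0 | 0.8 | 98.3 |
| north-east | 90.0 | 1.2 | 98.3 |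
| north-east | 150 | 2.3 | 97.1 |
| north-east | 180 | 2.2 | 96.1 |
| north-east | 240 | 3.9 | 94.9 |

(readings scatter by 0.3 percentage points)

- the numbers in the tables scatter by 0.3 percentage points (one standard deviation)

* the best flask by amount of target, in percent of the substrate charged; "all alike" if 1.5 percentage points covers them all (eta / zeta / gamma / theta / all alike)
* amount of target at the end, in percent of the substrate charged, eta
* amount of target at the end, in percent of the substrate charged, zeta
* amount of target at the end, in percent of the substrate charged, gamma
* amount of target at the end, in percent of the substrate charged, theta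

In the north run at 50.0 min the fraction left was 68.8% and target held 17.5%, so the gap was 13.7%. Target over gap was 1.28; this ratio, target made per unit of substrate lost elsewhere, is what I called the target odds, a selectivity factor. The south run read 1.14 at 240 min. The north-east run, with 120 mM of first nucleophile against 60 mM at the same temperature, but also with 20 mM of substrate against 10 mM, read 3.25. That is a factor of 2.85 for a charge factor of 2.00, but its gap was 1.20% with a scatter of 0.3 percentage points on each reading, so I took the odds as simply proportional to the first nucleophile charge.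

The decision was whether the next flask should keep 60.0 mM of first nucleophile or take more. At that charge I expected a share of 0.561 of whatever was lost to reach target, so the flask that lost most should win. The fraction left fell with a constant of 0.00748 min⁻¹ in the north run against 2.01 × 10⁻⁴ min⁻¹ in the south run. I therefore picked zeta, which stays hot twice as long as eta. The north constant, read at 78 °C and held for 20 min, leaves 86.1%, so my low estimate for zeta was 7.80% target. For the next run I chose 240 mM of first nucleophile, with expected odds of 5.11.

The forecast gave zeta as best, with 11%, 20%, 1.1% and 0.03% for eta, zeta, gamma and theta, holding that “Target is roughly half of the substrate lost”.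

Zeta was best, with 13.9% target, against 7.13% in eta, 1.23% in gamma and 0.0243% in theta.

    second nucleophile + intermediate → other capture product (k = 256 M⁻¹ min⁻¹, Ea = 52.0 kJ mol⁻¹)
    first nucleophile + intermediate → target (k = 66.7 M⁻¹ min⁻¹, Ea = 38.0 kJ mol⁻¹)
    2 second nucleophile → self-condensation product (k = 2.11 M⁻¹ min⁻¹, Ea = 62.0 kJ mol⁻¹)
    substrate ⇌ intermediate (K = 0.00330, k = 0.0457 min⁻¹, Ea = 114 kJ mol⁻¹, ΔH = −24.0 kJ mol⁻¹)
    second nucleophile + protic impurity → quenched reagent (k = 9.56 M⁻¹ min⁻¹, Ea = 46.0 kJ mol⁻¹)
    (constants at 90 °C)

At 20.0 min zeta held 72.3% substrate and 13.7% other capture product, which is nearly all of the gap, so its target odds were 1.02 against the 1.28 read in the north run. The neighbour of zeta with 240 mM of first nucleophile held 32.9% target and 8.52% other capture product. Its odds were 3.86 against my 5.11, which is 3.78 times the odds of zeta for 4.00 times the charge.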